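The benzil is cut between ring B and its carbonyl carbon. Ring A, its ortho oxygen O1 and both diketone carbons (C3 and C2) are bought as 6-methoxybenzofuran-3(2H)-one. The key step exploits the acidic C2 methylene between O1 and the C3 carbonyl, whose enolate is an aromatic 3-oxidobenzofuran. One palladium-catalysed operation joins this C2 to C1 of a ring B aryl bromide that carries the prenyl group and two MOM ethers. Oxygenation of the remaining C2–H then gives a hemiketal that is the ring tautomer of the ortho-hydroxybenzil, and mild acid frees the phenols.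

Key step: step 4

Remark on the chemistry: an ortho-hydroxybenzil and the corresponding 2-aryl-2-hydroxybenzofuran-3(2H)-one are ring–chain tautomers of one substance; 15 and 16 are written as the open diketones, the form in which the target is drawn.

**Step 1**
Reactants: 1 resorcinol
Product: 2 1,3-bis(methoxymethoxy)benzene
Conditions: NaH, MOMCl, DMF, 0 °C → rt
Reagents that add atoms: chloromethyl methyl ether (MOMCl), COCCl
Why: Double Williamson etherification of the resorcinol dianion with the highly electrophilic alpha-chloro ether gives the bis-acetal, which serves both as phenol protection and as the directing group for the two lithiations that follow.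

**Step 2**
Reactants: 2 1,3-bis(methoxymethoxy)benzene; 3 prenyl bromide (1-bromo-3-methylbut-2-ene)
Product: 5 1,3-bis(methoxymethoxy)-2-(3-methylbut-2-en-1-yl)benzene, via aryllithium 4 (not isolated)
Conditions: n-BuLi, THF, 0 °C → rt; CuI (10 mol %), 3, −78 °C → rt
Reagents that add atoms: prenyl bromide (compound 3), CC(C)=CCBr
Why: Directed ortho-metalation occurs at C2, the position flanked and chelated by both methoxymethoxy groups, and the aryllithium (through a catalytic arylcopper species) displaces bromide from the primary terminus of prenyl bromide in an SN2 alkylation, which should give the linear prenyl isomer.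

**Step 3**
Reactants: 5 1,3-bis(methoxymethoxy)-2-(3-methylbut-2-en-1-yl)benzene
Product: 7 1-bromo-2,4-bis(methoxymethoxy)-3-(3-methylbut-2-en-1-yl)benzene, via aryllithium 6 (not isolated)
Conditions: n-BuLi, TMEDA, THF, −78 → 0 °C; BrCl2C–CCl2Br, −78 °C → rt
Reagents that add atoms: 1,2-dibromo-1,1,2,2-tetrachloroethane, BrC(Cl)(Cl)C(Cl)(Cl)Br
Why: A second directed ortho-metalation, steered kinetically by coordination of n-BuLi/TMEDA to a methoxymethoxy oxygen, should take the ring hydrogen at C4 (C4 and C6 are equivalent by symmetry) in preference to the benzylic allylic CH2, and the aryllithium is brominated by halogen transfer from a mild positive-bromine source that leaves the prenyl alkene untouched.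

**Step 4**
Reactants: 7 1-bromo-2,4-bis(methoxymethoxy)-3-(3-methylbut-2-en-1-yl)benzene; 8 6-methoxybenzofuran-3(2H)-one
Product: 11 racemic 2-[2,4-bis(methoxymethoxy)-3-(3-methylbut-2-en-1-yl)phenyl]-6-methoxybenzofuran-3(2H)-one, via coumaranone sodium enolate 9 (not isolated), via 2-aryl sodium enolate 10 (not isolated)
Conditions: Pd(OAc)2 (5 mol %), XPhos (2-dicyclohexylphosphino-2′,4′,6′-triisopropylbiphenyl, 10 mol %), NaOtBu (2.5 equiv), THF, 65 °C, Ar, 8 added slowly; AcOH, 0 °C
Reagents that add atoms: none
Why: Zerovalent palladium, formed in the flask from Pd(OAc)2 and XPhos, inserts into the C–Br bond of 7; the arylpalladium bromide exchanges bromide for the aromatic 3-oxidobenzofuran enolate 9, and reductive elimination from the carbon-bound (C2) palladium enolate forges the C2–aryl bond, the product resting as its enolate 10 until the acidic quench. The closest known reaction type is the palladium-catalysed alpha-arylation of cyclic aryl ketone enolates with aryl bromides, as used to turn chroman-4-ones into isoflavanones. No ring is formed. The new C2 stereocentre arises racemic and needs no control, because it becomes the planar ring B carbonyl carbon in step 5. The step needs C- over O-arylation and mono- over diarylation: the bulky ligand favours the C-bound enolate and fast C–C reductive elimination, and enolate 10 is tertiary, delocalised into two arenes and shielded by the single ortho methoxymethoxy group (itself buttressed by the prenyl group), so it should not couple again. Slow addition of 8 to the excess base leaves no free ketone for aldol self-condensation, the prenyl alkene sits meta to the palladium-bearing carbon and cannot engage in an intramolecular Heck reaction, and air is excluded because 10 oxidises readily.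

**Step 5**
Reactants: 11 racemic 2-[2,4-bis(methoxymethoxy)-3-(3-methylbut-2-en-1-yl)phenyl]-6-methoxybenzofuran-3(2H)-one
Product: 15 1-[2,4-bis(methoxymethoxy)-3-(3-methylbut-2-en-1-yl)phenyl]-2-(2-hydroxy-4-methoxyphenyl)ethane-1,2-dione, via 2-aryl potassium enolate 12 (not isolated), via 2-hydroperoxide 13 (not isolated), via 2-hydroxy hemiketal 14 (not isolated)
Conditions: KN(SiMe3)2, THF, −78 °C; O2 (1 atm), −78 °C; Ar purge, PPh3, −78 → 0 °C; AcOH
Reagents that add atoms: dioxygen, O=O
Why: Enolate autoxidation: the tertiary, doubly aryl-stabilised potassium enolate 12 combines with ground-state dioxygen at C2, PPh3 reduces hydroperoxide 13 at low temperature before it can fragment (a phosphine, unlike a phosphite, does not add to the 1,2-diketone), and the oxide of hemiketal 14 opens to the chelated phenoxide of the benzil, which AcOH protonates; the prenyl alkene and the acetals are inert here and the C2 stereocentre disappears.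

**Step 6**
Reactants: 15 1-[2,4-bis(methoxymethoxy)-3-(3-methylbut-2-en-1-yl)phenyl]-2-(2-hydroxy-4-methoxyphenyl)ethane-1,2-dione
Product: 16 licoagrodione, 1-[2,4-dihydroxy-3-(3-methylbut-2-en-1-yl)phenyl]-2-(2-hydroxy-4-methoxyphenyl)ethane-1,2-dione
Conditions: HCl (3 M aq), MeOH, rt
Reagents that add atoms: none
Why: Acid-catalysed acetal methanolysis of both MOM ethers (the one ortho to the carbonyl is assisted by chelation) should proceed at an acidity below that needed to protonate the trisubstituted prenyl alkene, as in the standard unmasking of 2,4-dihydroxy-3-prenylaryl ketones; no stereocentre is involved.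

**Compound list**
1 | resorcinol | Oc1cccc(O)c1 | starting material
2 | 1,3-bis(methoxymethoxy)benzene | COCOc1cccc(OCOC)c1 | intermediate
3 | prenyl bromide (1-bromo-3-methylbut-2-ene) | CC(C)=CCBr | starting material
4 | [2,6-bis(methoxymethoxy)phenyl]lithium | [Li]c1c(OCOC)cccc1OCOC | intermediate (not isolated)
5 | 1,3-bis(methoxymethoxy)-2-(3-methylbut-2-en-1-yl)benzene | COCOc1cccc(OCOC)c1CC=C(C)C | intermediate
6 | [2,4-bis(methoxymethoxy)-3-(3-methylbut-2-en-1-yl)phenyl]lithium | [Li]c1ccc(OCOC)c(CC=C(C)C)c1OCOC | intermediate (not isolated)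
7 | 1-bromo-2,4-bis(methoxymethoxy)-3-(3-methylbut-2-en-1-yl)benzene | COCOc1ccc(Br)c(OCOC)c1CC=C(C)C | intermediate
8 | 6-methoxybenzofuran-3(2H)-one | COc1ccc2c(c1)OCC2=O | starting material
9 | sodium 6-methoxybenzofuran-3-olate | [Na+].[O-]c1coc2cc(OC)ccc12 | intermediate (not isolated)
10 | sodium 2-[2,4-bis(methoxymethoxy)-3-(3-methylbut-2-en-1-yl)phenyl]-6-methoxybenzofuran-3-olate | [Na+].[O-]c1c(-c2ccc(OCOC)c(CC=C(C)C)c2OCOC)oc2cc(OC)ccc12 | intermediate (not isolated)
11 | racemic 2-[2,4-bis(methoxymethoxy)-3-(3-methylbut-2-en-1-yl)phenyl]-6-methoxybenzofuran-3(2H)-one | COc1ccc2c(c1)OC(c1ccc(OCOC)c(CC=C(C)C)c1OCOC)C2=O | intermediate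
12 | potassium 2-[2,4-bis(methoxymethoxy)-3-(3-methylbut-2-en-1-yl)phenyl]-6-methoxybenzofuran-3-olate | [K+].[O-]c1c(-c2ccc(OCOC)c(CC=C(C)C)c2OCOC)oc2cc(OC)ccc12 | intermediate (not isolated)
13 | racemic 2-[2,4-bis(methoxymethoxy)-3-(3-methylbut-2-en-1-yl)phenyl]-2-hydroperoxy-6-methoxybenzofuran-3(2H)-one | COc1ccc2c(c1)OC(OO)(c1ccc(OCOC)c(CC=C(C)C)c1OCOC)C2=O | intermediate (not isolated)
14 | racemic 2-[2,4-bis(methoxymethoxy)-3-(3-methylbut-2-en-1-yl)phenyl]-2-hydroxy-6-methoxybenzofuran-3(2H)-one | COc1ccc2c(c1)OC(O)(c1ccc(OCOC)c(CC=C(C)C)c1OCOC)C2=O | intermediate (not isolated)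
15 | 1-[2,4-bis(methoxymethoxy)-3-(3-methylbut-2-en-1-yl)phenyl]-2-(2-hydroxy-4-methoxyphenyl)ethane-1,2-dione | COc1ccc(C(=O)C(=O)c2ccc(OCOC)c(CC=C(C)C)c2OCOC)c(O)c1 | intermediate
16 | licoagrodione | COc1ccc(C(=O)C(=O)c2ccc(O)c(CC=C(C)C)c2O)c(O)c1 | target

**Total step count:** 6
**Longest linear sequence:** 6 steps (1 → 2 → 5 → 7 → 11 → 15 → 16); the coumaranone 8 enters at step 4.

**Steps most likely to fail**

Step 4. What may go wrong: aldol self-condensation of the coumaranone before it is fully enolised, O-arylation of the ambident enolate, or stalling of the oxidative addition at the electron-rich, ortho-substituted bromide. The fallback uses no palladium and takes both diketone carbons from a 1,2-dicarbonyl dication equivalent; it sets out from 7 and rejoins the route at 16. Purchased 2-bromo-5-methoxyphenol (COc1ccc(Br)c(O)c1) is protected (NaH, MOMCl, DMF) as 1-bromo-4-methoxy-2-(methoxymethoxy)benzene F1, and bromine–lithium exchange (n-BuLi, THF, −78 °C) turns this into [4-methoxy-2-(methoxymethoxy)phenyl]lithium F2. Separately, 7 is exchanged with n-BuLi (THF, −78 °C) back to aryllithium 6, which is added at −78 °C to 1,4-dimethylpiperazine-2,3-dione (CN1CCN(C)C(=O)C1=O); the addition should stop at the mono-adduct lithium 2-[2,4-bis(methoxymethoxy)-3-(3-methylbut-2-en-1-yl)phenyl]-1,4-dimethyl-3-oxopiperazin-2-olate F3. F2 is then added to the same flask and attacks the remaining amide carbonyl to give dilithium 2-[2,4-bis(methoxymethoxy)-3-(3-methylbut-2-en-1-yl)phenyl]-3-[4-methoxy-2-(methoxymethoxy)phenyl]-1,4-dimethylpiperazine-2,3-diolate F4. Aqueous HCl hydrolyses the bis-hemiaminal to 1-[2,4-bis(methoxymethoxy)-3-(3-methylbut-2-en-1-yl)phenyl]-2-[4-methoxy-2-(methoxymethoxy)phenyl]ethane-1,2-dione F5, and HCl in MeOH as in step 6 removes the three MOM groups and gives 16.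

Step 5. What may go wrong: fragmentation of the alpha-hydroperoxy ketone (C2–C3 cleavage through a dioxetane-type intermediate to an aryl salicylate) before it is reduced, or attack of peroxide on the freshly formed diketone. The fallback replaces the radical oxygenation by a closed-shell transfer of a single oxygen atom (Davis oxidation), so no hydroperoxide is formed; it sets out from 11 and returns at 15. Compound 11 is deprotonated with KN(SiMe3)2 (THF, −78 °C) to enolate 12, which is treated with racemic trans-2-(phenylsulfonyl)-3-phenyloxaziridine. The oxide of hemiketal 14 opens and an AcOH quench gives 15. No compound outside the list is made.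

Step 6. What may go wrong: acid-promoted cyclisation of the prenyl alkene onto a neighbouring phenol (chroman formation) competing with acetal cleavage. The fallback avoids protic acid by exchanging the acetals for silyl ethers; it sets out from 15 and returns at 16. Treatment of 15 with Me3SiOTf and 2,2′-bipyridyl (MeCN, 0 °C → rt) should transfer the methoxymethyl groups to the pyridine nitrogen and leave the tris(trimethylsilyl) ether of the target, 1-[3-(3-methylbut-2-en-1-yl)-2,4-bis(trimethylsilyloxy)phenyl]-2-[4-methoxy-2-(trimethylsilyloxy)phenyl]ethane-1,2-dione F6 (the ring A hydroxyl is expected to silylate as well under excess reagent). Addition of water at rt hydrolyses the silyl ethers to 16.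

**Further compounds**
F1 | step 4 | 1-bromo-4-methoxy-2-(methoxymethoxy)benzene | COCOc1cc(OC)ccc1Br
F2 | step 4 | [4-methoxy-2-(methoxymethoxy)phenyl]lithium | [Li]c1ccc(OC)cc1OCOC
F3 | step 4 | lithium 2-[2,4-bis(methoxymethoxy)-3-(3-methylbut-2-en-1-yl)phenyl]-1,4-dimethyl-3-oxopiperazin-2-olate | [Li+].[O-]C1(c2ccc(OCOC)c(CC=C(C)C)c2OCOC)N(C)CCN(C)C1=O
F4 | step 4 | dilithium 2-[2,4-bis(methoxymethoxy)-3-(3-methylbut-2-en-1-yl)phenyl]-3-[4-methoxy-2-(methoxymethoxy)phenyl]-1,4-dimethylpiperazine-2,3-diolate | [Li+].[Li+].[O-]C1(c2ccc(OCOC)c(CC=C(C)C)c2OCOC)N(C)CCN(C)C1([O-])c1ccc(OC)cc1OCOC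
F5 | step 4 | 1-[2,4-bis(methoxymethoxy)-3-(3-methylbut-2-en-1-yl)phenyl]-2-[4-methoxy-2-(methoxymethoxy)phenyl]ethane-1,2-dione | COCOc1cc(OC)ccc1C(=O)C(=O)c1ccc(OCOC)c(CC=C(C)C)c1OCOC
F0 | step 5 | none | none
F6 | step 6 | 1-[3-(3-methylbut-2-en-1-yl)-2,4-bis(trimethylsilyloxy)phenyl]-2-[4-methoxy-2-(trimethylsilyloxy)phenyl]ethane-1,2-dione | COc1ccc(C(=O)C(=O)c2ccc(O[Si](C)(C)C)c(CC=C(C)C)c2O[Si](C)(C)C)c(O[Si](C)(C)C)c1
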